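The balance of L is the invariant of the ochre flask: the L charged equals the L still free plus the L held in Z plus the L that went elsewhere, taking one L to each Z.

| flask | E | L | temperature | remark | time |
|---|---|---|---|---|---|
| ochre | 1 M | 0.80 M | 110 °C | the very flask that is asked about, followed so far |  |
| green | 1 M | 0.80 M | 116 °C | run made earlier |  |
| flask | 1.0 M | 0.800 M | 110 °C |  | 1.0 h |

- ochre (time / min: Z / %, E / %): 4.00: 36.2, 0.1; 6.00: 36.3, 0.2; 8.00: 36.8, 0.1; 15.0: 36.6, 1.0; 20.0: 35.8, 0; 30.0: 37.2, 0; 50.0: 36.2, 0.9
- green (time / min: Z / %, E / %): 4.00: 27.2, 0; 6.00: 27.9, 0; 8.00: 26.4, 0; 15.0: 27.1, 0; 20.0: 26.4, 0; 30.0: 26.9, 0.3; 50.0: 27.1, 0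

(standard deviation of a reading: 0.5 percentage points)

* Z, in percent of the E first charged, at 1.0 h
* the remedy with the largest gain of Z, or "none" below 2 percentage points (midnight / noon / summer / none)
* Z present, in percent of the E first charged, after midnight
* Z present, in percent of the E first charged, after noon

- the volume of additions can be left aside
- the numbers in the tables scatter with a standard deviation of 0.5 percentage points
- at the start none of E is in solution
- a reading or a percentage of Z counts all its forms, free or not

- midnight: at 1.0 h raise the temperature by 25 K, then wait 1.0 h
- noon: change nothing and wait 1.0 h more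
- summer: at 1.0 h add L, 50.0% of the amount charged, then wait 1.0 h

The solid E reads 0.1% at the first ochre reading, 4.00 min, so a balance with solid E has little to stand on from then on. Z lies flat up to 50.0 min, with a mean of 36.4%. My reading, an assumption at this stage, is that L is the limiting reagent. But the green run, hotter, stops lower at 27.0%, so L seems to have a second way out, and the two ways race.

With free L taken as nil, the ochre plateau gives a reading of 0.837 for S, the selectivity factor: Z made per L lost another way. Green gives 0.509. In powers of ten, that is a slope of 0.0359 /K in log10 S, falling as the flask gets hotter.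

My own reckoning therefore keeps Z at 36.4% after noon and after midnight, and expects a gain from added L, in summer, with its size left open.

The forecast sees “a fast exothermic equilibrium” instead. It gives 36.4% now, 36.4% after noon, 8.4% after midnight, and summer as the best remedy. The two part at midnight.

The flask gives 36.3% now, 36.3% after noon and 36.3% after midnight, and summer gains 19 percentage points.

    E ⇌ X, rate k1*(cs1 - [X]) while solid is left; crystals form when [X] > cs1 (solubility = 0.570 M, k = 0.00860 /s)
    X + L → Z (k = 0.620 /M/s, Ea = 75.0 kJ/mol)
    L → G (k = 0.0150 /s, Ea = 117 kJ/mol)
    Q ⇌ Z, rate k4*(cs4 - [Z]) while solid is left; crystals form when [Z] > cs4 (solubility = 0.330 M, k = 0.160 /s)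
    2 E → J (k = 0.00950 /M/s, Ea = 94.0 kJ/mol)
    (constants at 110 °C)

In the ochre flask, L → G, which makes the other product G, had 100% of its turnover up to 60.0 min behind it by 6.00 min, and X + L → Z, with X the dissolved E, had 100% by 12.0 min; at 60.0 min free L stood at 0%, and S there, Z with Q counted in over G, was 0.833. For the flask kept at 85 °C, the slope read from the two runs carries S from ochre to an estimated 6.61, which shares the charged L into an estimated 69.5% of Z; that flask ends at 70.5%, with 0% of its L left.

The runs are simulated from invented constants, noise included.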